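## Structural features

The target is a depsidone. Two benzene rings are joined twice, by a diaryl ether oxygen (a5–O–b1) and by an ester (a4–C(=O)–O–b2), which closes a seven-membered dioxepinone ring between them. Ring B also carries a fused five-membered hydroxy-lactone (a 3-hydroxyphthalide), with the carbonyl on b5 and the hemiacetal carbon on b6.

Ring A has five substituents (a1 OMe, a3 Me, a4 carbonyl, a5 ether oxygen, a6 CH2OH; only a2 is CH) and ring B is fully substituted. The ether oxygen is therefore flanked by four ortho groups (a4, a6, b2, b6).

The only stereocentre is the (R)-lactol carbon on b6. It has no stereogenic neighbour, and as the closed form of an ortho-formyl benzoic acid it can open and re-close, so its configuration is labile to acid and base.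

The fragile groups are the lactol, the aryl ester of the seven-membered ring (opened by alkoxide or hydroxide), and the a6 benzylic alcohol (ionised by strong acid, cleaved by hydrogenolysis). Ring B is para-dioxygenated and becomes oxidisable when b1 or b4 is a free phenol.

The real difficulty is twofold: a tetra-ortho-substituted diaryl ether, and enantiopurity at a centre that racemises.

The key step exploits the orsellinate pattern of ring A: carboxyl on a4, oxygen on a5 and a1, methyl on a3. Read as the chain a4–a5–a6–a1–a2–a3, ring A is a triketide whose 3- and 5-carbonyls are enol ethers (the aryl ether at a5, the methyl ether at a1). Bonds a6–a1 and a4–a3 can therefore be made by Michael and aldol chemistry on a chain that already hangs from the b1 oxygen.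

## Logic of the disconnections

**23 back to 22 and 21.** No skeletal bond is cut; the three acetyl C–O bonds of 22 are removed and behind 22 stands the racemate 21. The lactol carbon epimerises by ring opening, so it is made racemic and then funnelled into one enantiomer by an acylation that is faster for the (R)-lactol while both lactols interconvert. The acetal ester in 22 cannot open and stores the configuration. The gain is that everything up to 21 can ignore stereochemistry. The demand is a catalyst that tells the enantiomers of a crowded lactol apart, and a final deacylation free of acid and base.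

**21 back to 20.** The lactone O–C(b5 carbonyl) bond and the hemiacetal C–O bond are cut, giving a methyl ester and a cyclic acetal; the a6 hydroxyl is silylated. A free lactol or aldehyde would not survive amide base, silyl triflate, hydrogenolysis or carbodiimide. The gain is that all masks fall in one acid operation. The demand is that the aldehyde hydrate displaces methanol from the neighbouring ester in acid mild enough for the a6 benzylic alcohol.

**20 back to 19 and 18.** The ester C–O bond between the a4 carbonyl and the b2 oxygen is cut, then the three O–benzyl bonds. The seven-membered ring closes from a seco acid in which the ether already holds both rings side by side. The gain is an acyclic diaryl ether with every oxygen differentiated. The demand is acylation of a di-ortho-flanked phenol by a di-ortho-flanked acid while the chelated b4 phenol stays out, and a hydrogenolysis that spares the benzylic silyl ether and the aryl acetal.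

**18 back to 12 and 15 (key).** Bonds a6–a1 and a4–a3 are cut. This removes ring A altogether and turns the crowded ether oxygen into an enol-ether oxygen, which can be made by conjugate addition instead of aryl coupling. The demand is reaction first through the γ-carbon and then the α-carbon of 12, each at the right carbon of 15. Ring B must also tolerate amide base and silyl triflate, so 12 carries benzyl ethers, a methyl ester and a cyclic acetal, and no open-chain acetal or alkoxymethyl ether.

**12 back to 8 and 11.** The enol-ether C–O bond (a5–O) is cut. A phenol adds to the β-carbon of an ynoate, giving two fragments of similar size. The demand is β- rather than γ-addition of a hindered phenol, and E geometry, which places the γ-CH2 cis to the ester for the later deprotonation.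

**11 back to 9; 15 back to 13 and 14.** The alkyne–carboxyl C–C bond and the bond between the acetyl carbon and the ketene-acetal carbon are cut. Both are single acylations of purchasable nucleophiles.

**8 back to 1 through 7, 6, 5, 4 and 2.** The b5–CO2Me bond, the acetal, the C–Br bond, the b6–CHO bond, the b1 C–O bond and the benzyl ethers are cut in turn. The order follows the directing effects. The formyl group of 1 is traded for the b1 oxygen, which leaves one free phenol among three oxygens without any selective protection. That phenol directs formylation to b6. The last open position, b5, activated by both benzyloxy groups, takes bromine and then the ester carbon. The demand is only that each substitution has a single possible site.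

## Other disconnections considered

**Alternative 1:** The cut removes the three bonds that close the seven-membered ring: b1 O–a5, a4–C(=O) and C(=O)–O(b2). This leaves catechol A2 (7-benzyloxy-4,5-dihydroxy-6-methylphthalide), fluoro-iodoarene A3 (2-fluoro-3-iodo-6-methoxy-4-methylbenzaldehyde) and CO. In the forward step K2CO3 forms the dianion of A2, one phenoxide displaces the fluoride of A3 (activated by the ortho aldehyde), and Pd(OAc)2 with a bisphosphine inserts CO into the C–I bond; the second phenoxide captures the acyl-palladium to give A1.

- In its favour: two arenes and CO would give the whole tricyclic core in one pot, and fluoride displacement next to an aldehyde is a dependable way to a crowded diaryl ether. On steps to the depsidone core, and on reliance on established reaction types, it is better than the chosen plan.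
- Against it: both phenoxide oxygens of A2 are di-ortho-flanked and nothing forces b1 to attack first. Arylation at b2 followed by carbonylation would interchange ether and ester, and base could scramble the ether by Smiles rearrangement.
- After A1 two carbons are at the wrong oxidation level. The a6 aldehyde must be reduced beside an aryl ester, and the phthalide CH2 must be oxidised to the lactol in the presence of a benzylic alcohol and two aryl methyl groups, with no selective handle.
- The stereocentre would still need the same dynamic resolution, so on that point the two plans are equal.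
- In the chosen plan only the b1 phenol of 8 is free and b6 enters at the aldehyde level (step 3), so neither question arises. The price is a longer route and an annulation that is an extension of precedent.

**Alternative 2:** The cut takes ring A apart into three alkynes (bonds a6–a1, a2–a3, a4–a5). The precursor is triyne A5, in which ring B carries on b1 an aryl ynol ether tethered through CH2–O–Si(i-Pr)2 to a methoxyethynyl group, and on b2 a but-2-ynoate ester. In the forward step a monovalent rhodium catalyst such as RhCl(PPh3)3 cyclotrimerises A5 to A4, closing ring A, the lactone and a temporary siloxane ring.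

- In its favour: three rings and three C–C bonds in one step, regiochemistry fixed entirely by the tethers, and a silicon bridge that would later leave a2–H and a6–CH2OH. It forms the lactone in the same step and is better than the chosen plan there, which needs separate hydrogenolysis and lactonisation. Neutral rhodium conditions would also be kinder to acetals than silyl triflate, again a point for this alternative.
- Equal point: like the chosen plan, it builds ring A onto the b1 oxygen and avoids aryl–aryl ether coupling.
- Against it: A5 contains two ynol ethers (one an aryl alkynyl ether on a hexasubstituted phenol) and an alkynoate aryl ester, all prone to hydration, rearrangement to ketenes and acyl transfer. Assembling them would take more steps than the annulation saves. The ester tether must adopt its less favoured conformation to close a seven-membered ring, so oligomerisation would compete.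
- The stereocentre is left to the end exactly as in the chosen plan. Overall step economy favours the chosen plan because 12 is made from stable fragments in one step.

**Alternative 3:** The cut opens the lactol ring (the b5–carbonyl bond, the lactone C–O bond and the acetal C–O bond), leaving bromo aldehyde A7, CO and benzyl alcohol. In the forward step, under Pd(OAc)2 and a chiral bisphosphine, the alcohol forms a hemiacetal, palladium inserts into the C–Br bond and takes up CO, and the hemiacetal hydroxyl captures the acyl-palladium to give the (R)-O-benzyl acetal A6.

- In its favour: the stereocentre would be set by catalyst control late and stored as a configurationally stable acetal. Hydrogenolysis would then free the lactol under neutral conditions together with the b4 benzyl ether. On end-game step count, and on avoiding an acylation/deacylation detour, it is better than the chosen plan.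
- Equal point: A7 could be reached by the same ring A annulation with bromine kept on b5, so the two plans are equal on ring A.
- Against it: the racemic carbonylative closure is an established reaction type, but enantioselection between rapidly exchanging hemiacetals by a chiral acyl-palladium would be a new method, applied to a di-ortho-flanked bromide.
- Amine base and benzyl alcohol at the temperature of carbonylation threaten the aryl ester of the seven-membered ring. The final hydrogenolysis must cleave O–CH2Ph without breaking the C–O bonds at the lactol carbon or at a6.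
- The chosen plan carries out the same carbonylation early, racemically and on a simple arene (step 6), and sets the stereocentre by a known type of acylative dynamic resolution.

Key step: step 10

**Assumptions**

- Assumption: the lactol carbon of 23 epimerises only under acid or base catalysis (through the open formyl acid), so 23, set free and isolated in a neutral aprotic medium at or below room temperature, is taken to keep its configuration.
- Design remark: a dimethyl acetal and a methoxymethyl ether on ring B would be ionised by the silyl triflate of the key step, so ring B carries a 5,5-dimethyl-1,3-dioxane on b6 and benzyl ethers on both b2 and b4, which also saves a separate deprotection.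
- Remark: 1, 9, 13 and 14 are taken as purchasable.

## Route

Step 1
Reactants: 1 2,4-dihydroxy-3-methylbenzaldehyde
Product: 2 2,4-bis(benzyloxy)-3-methylbenzaldehyde
Conditions: BnBr (2.5 equiv), K2CO3, KI (cat.), DMF, 70 °C
Reagents that add atoms: benzyl bromide, BrCc1ccccc1
Why: Williamson ether synthesis; excess bromide and heat also alkylate the hydrogen-bonded 2-hydroxyl, and both benzyl groups later leave together with the benzyl ester.

Step 2
Reactants: 2 2,4-bis(benzyloxy)-3-methylbenzaldehyde
Product: 4 2,4-bis(benzyloxy)-3-methylphenol, via aryl formate 3 (not isolated)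
Conditions: mCPBA, CH2Cl2, 0 °C → rt; then K2CO3 (cat.), MeOH, rt
Reagents that add atoms: 3-chloroperoxybenzoic acid, O=C(OO)c1cccc(Cl)c1
Why: Baeyer–Villiger (Dakin-type) oxidation, in which the electron-rich aryl group migrates to oxygen; methanolysis of the formate frees one phenol, the future b1 oxygen, next to two benzyl ethers.

Step 3
Reactants: 4 2,4-bis(benzyloxy)-3-methylphenol
Product: 5 3,5-bis(benzyloxy)-2-hydroxy-4-methylbenzaldehyde
Conditions: MgCl2, Et3N, (CH2O)n, MeCN, reflux
Reagents that add atoms: formaldehyde (as paraformaldehyde), C=O
Why: magnesium-phenoxide-directed ortho-formylation (Casnati–Skattebøl); only one ortho position is open, and a second formaldehyde accepts hydride from the intermediate benzylic alkoxide to give the aldehyde on b6.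

Step 4
Reactants: 5 3,5-bis(benzyloxy)-2-hydroxy-4-methylbenzaldehyde
Product: 6 3,5-bis(benzyloxy)-2-bromo-6-hydroxy-4-methylbenzaldehyde
Conditions: NBS, MeCN, 0 °C → rt, dark
Reagents that add atoms: N-bromosuccinimide, O=C1CCC(=O)N1Br
Why: electrophilic aromatic bromination at the only free ring carbon (b5), which is ortho and para to the two benzyloxy groups.

Step 5
Reactants: 6 3,5-bis(benzyloxy)-2-bromo-6-hydroxy-4-methylbenzaldehyde
Product: 7 2,4-bis(benzyloxy)-5-bromo-6-(5,5-dimethyl-1,3-dioxan-2-yl)-3-methylphenol
Conditions: 2,2-dimethylpropane-1,3-diol, PPTS (cat.), toluene, reflux, Dean–Stark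
Reagents that add atoms: 2,2-dimethylpropane-1,3-diol, OCC(C)(C)CO
Why: acid-catalysed acetalisation with removal of water; the neopentyl-glycol acetal is chosen because it should resist base, palladium catalysis and catalytic silyl triflate, and the phenol stays free.

Step 6
Reactants: 7 2,4-bis(benzyloxy)-5-bromo-6-(5,5-dimethyl-1,3-dioxan-2-yl)-3-methylphenol
Product: 8 methyl 2,4-bis(benzyloxy)-6-(5,5-dimethyl-1,3-dioxan-2-yl)-5-hydroxy-3-methylbenzoate
Conditions: Pd(OAc)2 (5 mol%), 4,5-bis(diphenylphosphino)-9,9-dimethylxanthene (10 mol%), Et3N, CO (10 bar), MeOH–toluene, 100 °C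
Reagents that add atoms: carbon monoxide, [C-]#[O+]; methanol, CO
Why: palladium-catalysed alkoxycarbonylation of an aryl bromide (oxidative addition, CO insertion, methanolysis of the acyl-palladium); the wide-bite-angle bisphosphine suits a hindered electron-rich bromide, and the acetal keeps the aldehyde from capturing the acyl-palladium.

Step 7
Reactants: 9 tert-butyl(but-3-yn-1-yloxy)dimethylsilane
Product: 11 benzyl 5-[(tert-butyldimethylsilyl)oxy]pent-2-ynoate, via lithium acetylide 10 (not isolated)
Conditions: n-BuLi, THF, −78 °C; then ClCO2Bn, −78 → 0 °C
Reagents that add atoms: benzyl chloroformate, O=C(Cl)OCc1ccccc1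
Why: deprotonation of the terminal alkyne and C-acylation of the acetylide by the chloroformate, a standard ynoate synthesis.

Step 8
Reactants: 8 methyl 2,4-bis(benzyloxy)-6-(5,5-dimethyl-1,3-dioxan-2-yl)-5-hydroxy-3-methylbenzoate; 11 benzyl 5-[(tert-butyldimethylsilyl)oxy]pent-2-ynoate
Product: 12 benzyl (2E)-3-[2,4-bis(benzyloxy)-6-(5,5-dimethyl-1,3-dioxan-2-yl)-5-(methoxycarbonyl)-3-methylphenoxy]-5-[(tert-butyldimethylsilyl)oxy]pent-2-enoate
Conditions: PMe3 (20 mol%), CH2Cl2, 0 °C → rt
Reagents that add atoms: none
Why: phosphine-catalysed oxa-Michael addition, in which the phosphine–ynoate zwitterion deprotonates the phenol and the phenoxide adds to the β-carbon; a small trialkylphosphine at room temperature should favour β- over γ-addition, and reversible addition should settle on the E isomer (aryloxy trans to the ester), which places the γ-CH2 cis to the ester.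

Step 9
Reactants: 13 1,1-dimethoxyethene; 14 acetyl chloride
Product: 15 4,4-dimethoxybut-3-en-2-one
Conditions: Et3N, Et2O, 0 °C → rt
Reagents that add atoms: none
Why: C-acylation of a ketene acetal by an acid chloride; the amine takes HCl from the oxocarbenium intermediate and leaves the push–pull enone.

Step 10
Reactants: 12 benzyl (2E)-3-[2,4-bis(benzyloxy)-6-(5,5-dimethyl-1,3-dioxan-2-yl)-5-(methoxycarbonyl)-3-methylphenoxy]-5-[(tert-butyldimethylsilyl)oxy]pent-2-enoate; 15 4,4-dimethoxybut-3-en-2-one
Product: 18 benzyl 2-[2,4-bis(benzyloxy)-6-(5,5-dimethyl-1,3-dioxan-2-yl)-5-(methoxycarbonyl)-3-methylphenoxy]-3-{[(tert-butyldimethylsilyl)oxy]methyl}-4-methoxy-6-methylbenzoate, via silyl dienol ether 16 (not isolated), via open-chain dienone 17 (not isolated)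
Conditions: LDA (LiN(i-Pr)2), TMSCl, THF, −78 °C; volatiles removed; then 15, TMSOTf (10 mol%), 2,6-di-tert-butylpyridine (10 mol%), CH2Cl2, −78 → −20 °C; then DBU, 0 °C → rt
Reagents that add atoms: none
Why: Proposed new method: LDA removes a γ-proton of 12 that lies cis to the ester, and TMSCl traps the dienolate on oxygen as 16. TMSOTf silylates the carbonyl oxygen of 15 to a 1,1-dimethoxy-3-silyloxyallyl cation whose charge sits on the ketene-acetal carbon; the γ-carbon of 16 (a6), which carries the largest HOMO coefficient of a 1,3-dioxygenated silyl dienol ether, adds there in a vinylogous Mukaiyama–Michael reaction, and loss of methoxytrimethylsilane restores the β-methoxy enone in 17 (bond a6–a1). DBU then removes the doubly vinylogous a6 proton, the ester α-carbon (a4) closes on the ketone (a3) in a 6-(enolexo)-exo-trig aldol, and loss of water aromatises ring A (bond a4–a3). The closest known reaction type is the formal [3+3] cyclocondensation of 1,3-bis(silyloxy)-1,3-dienes with 3-alkoxy and 3,3-dialkoxy enones to salicylates, together with γ-selective vinylogous Mukaiyama additions of 1,3-dialkoxy-1-silyloxy dienes; what is new is a diene whose 3-oxygen is an aryl ether and therefore survives in the product. No stereocentre is formed. The step needs γ- over α-attack and conjugate over carbonyl attack in the first bond formation, which fixes OMe on a1 and Me on a3; the orbital coefficients of 16, the shielding of its α-carbon by the hexasubstituted aryloxy group and the charge distribution of silylated 15 should secure both, and once 17 is formed only one six-membered closure is possible. Benzyl ethers, the hindered methyl ester and the cyclic acetal of ring B should tolerate LDA at −78 °C and a catalytic amount of silyl triflate buffered by the hindered pyridine.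

Step 11
Reactants: 18 benzyl 2-[2,4-bis(benzyloxy)-6-(5,5-dimethyl-1,3-dioxan-2-yl)-5-(methoxycarbonyl)-3-methylphenoxy]-3-{[(tert-butyldimethylsilyl)oxy]methyl}-4-methoxy-6-methylbenzoate
Product: 19 3-{[(tert-butyldimethylsilyl)oxy]methyl}-2-[6-(5,5-dimethyl-1,3-dioxan-2-yl)-2,4-dihydroxy-5-(methoxycarbonyl)-3-methylphenoxy]-4-methoxy-6-methylbenzoic acid
Conditions: H2 (1 atm), Pd/C (10%), EtOAc, rt, stopped after three equivalents of H2
Reagents that add atoms: none
Why: hydrogenolysis of one benzyl ester and two aryl benzyl ethers; in neutral ethyl acetate these cleave much faster than the benzylic silyl ether or the aryl acetal, both of which sit on crowded ring positions.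

Step 12
Reactants: 19 3-{[(tert-butyldimethylsilyl)oxy]methyl}-2-[6-(5,5-dimethyl-1,3-dioxan-2-yl)-2,4-dihydroxy-5-(methoxycarbonyl)-3-methylphenoxy]-4-methoxy-6-methylbenzoic acid
Product: 20 protected depsidone (dibenzo[b,e][1,4]dioxepin-11-one with a1 OMe, a3 Me, a6 CH2OSi(t-Bu)Me2, b3 Me, b4 OH, b5 CO2Me and b6 5,5-dimethyl-1,3-dioxan-2-yl)
Conditions: DCC, DMAP (cat.), CH2Cl2 (0.005 M), 0 °C → rt
Reagents that add atoms: none
Why: carbodiimide (Steglich-type) lactonisation, the classical depsidone ring closure; the ether holds the b2 phenol next to the activated a4 acid, while the b4 phenol is para to the ether oxygen, cannot reach the acid within the molecule, and is deactivated by its hydrogen bond to the b5 ester.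

Step 13
Reactants: 20 protected depsidone
Product: 21 racemic lactol (the target, racemic at the lactol carbon)
Conditions: 1 M aq. H2SO4–THF (1:2), 45 °C
Reagents that add atoms: water, O
Why: acid hydrolysis of the silyl ether and the cyclic acetal; the freed aldehyde, through its hydrate or through participation of the ester carbonyl, displaces methanol from the neighbouring ester and closes the hydroxy-lactone (pseudo-acid formation), with a non-nucleophilic acid and excess water to protect the a6 benzylic alcohol.

Step 14
Reactants: 21 racemic lactol
Product: 22 (R)-triacetate (acetyl groups on the lactol oxygen, the a6 CH2O and the b4 phenol)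
Conditions: Ac2O (5 equiv), benzotetramisole (10 mol%, the antipode that acylates the (R)-lactol faster), i-Pr2NEt, CHCl3, 0 °C
Reagents that add atoms: acetic anhydride, CC(=O)OC(C)=O
Why: acylative dynamic kinetic resolution of a 3-hydroxyphthalide; the amine keeps the two lactols in exchange through the open formyl carboxylate, the chiral acyl-isothiouronium ion acylates the (R)-lactol faster, and the resulting acetal ester cannot open, so the catalyst sets the (R) centre. The primary alcohol and the phenol are acetylated without stereochemical consequence.

Step 15
Reactants: 22 (R)-triacetate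
Product: 23 target, (R)-lactol
Conditions: immobilised Candida antarctica lipase B, n-BuOH, t-BuOMe, 25 °C; filtration, evaporation below 25 °C
Reagents that add atoms: none
Why: lipase-catalysed transesterification of the three acetates to butanol; cleavage is at the acyl–oxygen bond, so the C–O bond at the lactol carbon is untouched and the configuration is retained, and the neutral aprotic medium avoids ring opening.

## Compound list

1 | 2,4-dihydroxy-3-methylbenzaldehyde | O=Cc1ccc(O)c(C)c1O | starting material
2 | 2,4-bis(benzyloxy)-3-methylbenzaldehyde | O=Cc1ccc(OCc2ccccc2)c(C)c1OCc1ccccc1 | intermediate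
3 | 2,4-bis(benzyloxy)-3-methylphenyl formate | O=COc1ccc(OCc2ccccc2)c(C)c1OCc1ccccc1 | intermediate (not isolated)
4 | 2,4-bis(benzyloxy)-3-methylphenol | Oc1ccc(OCc2ccccc2)c(C)c1OCc1ccccc1 | intermediate
5 | 3,5-bis(benzyloxy)-2-hydroxy-4-methylbenzaldehyde | O=Cc1cc(OCc2ccccc2)c(C)c(OCc2ccccc2)c1O | intermediate
6 | 3,5-bis(benzyloxy)-2-bromo-6-hydroxy-4-methylbenzaldehyde | O=Cc1c(Br)c(OCc2ccccc2)c(C)c(OCc2ccccc2)c1O | intermediate
7 | 2,4-bis(benzyloxy)-5-bromo-6-(5,5-dimethyl-1,3-dioxan-2-yl)-3-methylphenol | Oc1c(OCc2ccccc2)c(C)c(OCc2ccccc2)c(Br)c1C1OCC(C)(C)CO1 | intermediate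
8 | methyl 2,4-bis(benzyloxy)-6-(5,5-dimethyl-1,3-dioxan-2-yl)-5-hydroxy-3-methylbenzoate | COC(=O)c1c(OCc2ccccc2)c(C)c(OCc2ccccc2)c(O)c1C1OCC(C)(C)CO1 | intermediate
9 | tert-butyl(but-3-yn-1-yloxy)dimethylsilane | C#CCCO[Si](C)(C)C(C)(C)C | starting material
10 | lithium 4-[(tert-butyldimethylsilyl)oxy]but-1-yn-1-ide | [Li]C#CCCO[Si](C)(C)C(C)(C)C | intermediate (not isolated)
11 | benzyl 5-[(tert-butyldimethylsilyl)oxy]pent-2-ynoate | O=C(OCc1ccccc1)C#CCCO[Si](C)(C)C(C)(C)C | intermediate
12 | benzyl (2E)-3-[2,4-bis(benzyloxy)-6-(5,5-dimethyl-1,3-dioxan-2-yl)-5-(methoxycarbonyl)-3-methylphenoxy]-5-[(tert-butyldimethylsilyl)oxy]pent-2-enoate | O=C(OCc1ccccc1)/C=C(/Oc1c(OCc2ccccc2)c(C)c(OCc2ccccc2)c(C(=O)OC)c1C1OCC(C)(C)CO1)CCO[Si](C)(C)C(C)(C)C | intermediate (key-step precursor)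
13 | 1,1-dimethoxyethene | C=C(OC)OC | starting material
14 | acetyl chloride | CC(=O)Cl | starting material
15 | 4,4-dimethoxybut-3-en-2-one | CC(=O)C=C(OC)OC | intermediate
16 | 1-benzyloxy-1-(trimethylsilyloxy)-3-(ring B aryloxy)-5-[(tert-butyldimethylsilyl)oxy]penta-1,3-diene (silyl dienol ether of 12, double-bond geometry not fixed) | C[Si](C)(C)OC(OCc1ccccc1)=CC(Oc1c(OCc2ccccc2)c(C)c(OCc2ccccc2)c(C(=O)OC)c1C1OCC(C)(C)CO1)=CCO[Si](C)(C)C(C)(C)C | intermediate (not isolated)
17 | benzyl 3-(ring B aryloxy)-4-{[(tert-butyldimethylsilyl)oxy]methyl}-5-methoxy-7-oxoocta-2,5-dienoate (racemic, double-bond isomers) | CC(=O)C=C(OC)C(CO[Si](C)(C)C(C)(C)C)C(Oc1c(OCc2ccccc2)c(C)c(OCc2ccccc2)c(C(=O)OC)c1C1OCC(C)(C)CO1)=CC(=O)OCc1ccccc1 | intermediate (not isolated)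
18 | benzyl 2-[2,4-bis(benzyloxy)-6-(5,5-dimethyl-1,3-dioxan-2-yl)-5-(methoxycarbonyl)-3-methylphenoxy]-3-{[(tert-butyldimethylsilyl)oxy]methyl}-4-methoxy-6-methylbenzoate | COc1cc(C)c(C(=O)OCc2ccccc2)c(Oc2c(OCc3ccccc3)c(C)c(OCc3ccccc3)c(C(=O)OC)c2C2OCC(C)(C)CO2)c1CO[Si](C)(C)C(C)(C)C | intermediate (key-step product)
19 | 3-{[(tert-butyldimethylsilyl)oxy]methyl}-2-[6-(5,5-dimethyl-1,3-dioxan-2-yl)-2,4-dihydroxy-5-(methoxycarbonyl)-3-methylphenoxy]-4-methoxy-6-methylbenzoic acid | COc1cc(C)c(C(=O)O)c(Oc2c(O)c(C)c(O)c(C(=O)OC)c2C2OCC(C)(C)CO2)c1CO[Si](C)(C)C(C)(C)C | intermediate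
20 | protected depsidone: seven-membered lactone closed, a6 CH2OSi(t-Bu)Me2, b4 OH, b5 CO2Me, b6 5,5-dimethyl-1,3-dioxan-2-yl | COc1cc(C)c2c(c1CO[Si](C)(C)C(C)(C)C)Oc1c(c(C)c(O)c(C(=O)OC)c1C1OCC(C)(C)CO1)OC2=O | intermediate
21 | racemic lactol (target constitution, both configurations at the lactol carbon) | COc1cc(C)c2c(c1CO)Oc1c(c(C)c(O)c3c1C(O)OC3=O)OC2=O | intermediate
22 | (R)-triacetate: lactol O-acetate with (R) configuration, a6 CH2OAc, b4 OAc | COc1cc(C)c2c(c1COC(C)=O)Oc1c(c(C)c(OC(C)=O)c3c1[C@H](OC(C)=O)OC3=O)OC2=O | intermediate
23 | CNP0367167.1, (R)-lactol | COc1cc(C)c2c(c1CO)Oc1c(c(C)c(O)c3c1[C@H](O)OC3=O)OC2=O | target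

## Step count and risks

Total: 15 steps. Longest linear sequence: 13 steps (1–6, 8, 10–15).

**Step 10 (key step, proposed as a new method).**
- Most likely failure: bond formation through the α-carbon or at the carbonyl carbon of 15, which would scramble the substitution of ring A. Also possible are ionisation of the allylic silyloxy group or of the cyclic acetal by the silyl triflate, loss of silanolate from the a6 anion under DBU, or a stall at the open-chain stage because the α-carbon of a β-aryloxy enoate is a weaker nucleophile than that of a β-keto ester.
- Fallback, known chemistry, from 11 back to 18. Pyrrolidine adds to 11 to give benzyl 5-[(tert-butyldimethylsilyl)oxy]-3-(pyrrolidin-1-yl)pent-2-enoate F1, which wet silica and oxalic acid hydrolyse to benzyl 5-[(tert-butyldimethylsilyl)oxy]-3-oxopentanoate F2. TMSCl/Et3N gives benzyl 5-[(tert-butyldimethylsilyl)oxy]-3-(trimethylsilyloxy)pent-2-enoate F3, and LDA/TMSCl gives 1-benzyloxy-1,3-bis(trimethylsilyloxy)-5-[(tert-butyldimethylsilyl)oxy]penta-1,3-diene F4. The established TiCl4-mediated [3+3] cyclocondensation of F4 with 15 (CH2Cl2, −78 °C → rt) would give benzyl 3-{[(tert-butyldimethylsilyl)oxy]methyl}-2-hydroxy-4-methoxy-6-methylbenzoate F5. Tf2O/pyridine gives benzyl 3-{[(tert-butyldimethylsilyl)oxy]methyl}-4-methoxy-6-methyl-2-[(trifluoromethanesulfonyl)oxy]benzoate F6. Palladium-catalysed C–O coupling of F6 with 8 (Pd(OAc)2, 2-(di-tert-butylphosphino)-2',4',6'-triisopropylbiphenyl, K3PO4, toluene, 100 °C) returns to 18, at the price of an aryl–oxygen coupling between two di-ortho-substituted partners.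

**Step 8.**
- Most likely failure: slow addition of the di-ortho-flanked phenoxide, phosphine-induced isomerisation of 11 followed by γ-addition, or incomplete equilibration to the E isomer.
- Fallback, from 11 back to 12. LiCl and AcOH in MeCN add HCl across 11 to give benzyl (2Z)-3-chloro-5-[(tert-butyldimethylsilyl)oxy]pent-2-enoate F7. Addition–elimination with the potassium salt of 8 (K2CO3, DMF, 50 °C) replaces chloride and, by reversible phenoxide addition, should settle on the E isomer 12.

**Step 12.**
- Most likely failure: rearrangement of the O-acylisourea to an N-acylurea because the hindered phenol captures it slowly, or intermolecular esterification.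
- Fallback, from 19 back to 20. 2,2'-Dipyridyl disulfide and PPh3 convert 19 into its S-(pyridin-2-yl) thioester F8. AgOTf in dilute toluene then activates the thioester for closure onto the b2 phenol (double-activation lactonisation).

**Step 13.**
- Most likely failure: a stall after acetal and silyl ether cleavage because the hindered aldehyde hydrate displaces methanol slowly, or ionisation of the a6 benzylic alcohol if the acid is forced.
- Fallback, from 20 back to 21. Acid hydrolysis is stopped at methyl ester aldehyde F9 (a6 CH2OH, b5 CO2Me, b6 CHO). F9 is then stirred briefly in THF–phosphate buffer at pH 8, where the hydrate anion attacks the neighbouring ester and expels methoxide; acidification gives 21.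

**Step 14.**
- Most likely failure: weak discrimination between the lactol enantiomers because the aryloxy group crowds the lactol carbon, or uncatalysed background acylation that lowers the enantiomeric purity.
- Fallback, from 21 back to 23. A lipase chosen by screening for (R)-preference, with vinyl acetate in toluene and a trace of Et3N to keep the lactols in exchange, would give the (R)-diacetate F10 (lactol O-acetate and a6 CH2OAc, b4 OH free) by enzymatic dynamic resolution. The conditions of step 15 then take F10 to 23.

**Step 15.**
- Most likely failure: slow enzymatic cleavage of the hindered acetal ester, and partial racemisation of the freed lactol during the long contact time.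
- Fallback, from 21 back to 23, bypassing 22. The free lactols are separated on a chiral stationary phase with a neutral aprotic eluent at low temperature. The unwanted (S)-lactol F11 is returned to 21 by a catalytic amount of Et3N and recycled.

## Further compounds

F1 | step 10 | benzyl 5-[(tert-butyldimethylsilyl)oxy]-3-(pyrrolidin-1-yl)pent-2-enoate | O=C(OCc1ccccc1)C=C(CCO[Si](C)(C)C(C)(C)C)N1CCCC1
F2 | step 10 | benzyl 5-[(tert-butyldimethylsilyl)oxy]-3-oxopentanoate | O=C(CC(=O)OCc1ccccc1)CCO[Si](C)(C)C(C)(C)C
F3 | step 10 | benzyl 5-[(tert-butyldimethylsilyl)oxy]-3-(trimethylsilyloxy)pent-2-enoate | C[Si](C)(C)OC(CCO[Si](C)(C)C(C)(C)C)=CC(=O)OCc1ccccc1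
F4 | step 10 | 1-benzyloxy-1,3-bis(trimethylsilyloxy)-5-[(tert-butyldimethylsilyl)oxy]penta-1,3-diene | C[Si](C)(C)OC(OCc1ccccc1)=CC(O[Si](C)(C)C)=CCO[Si](C)(C)C(C)(C)C
F5 | step 10 | benzyl 3-{[(tert-butyldimethylsilyl)oxy]methyl}-2-hydroxy-4-methoxy-6-methylbenzoate | COc1cc(C)c(C(=O)OCc2ccccc2)c(O)c1CO[Si](C)(C)C(C)(C)C
F6 | step 10 | benzyl 3-{[(tert-butyldimethylsilyl)oxy]methyl}-4-methoxy-6-methyl-2-[(trifluoromethanesulfonyl)oxy]benzoate | COc1cc(C)c(C(=O)OCc2ccccc2)c(OS(=O)(=O)C(F)(F)F)c1CO[Si](C)(C)C(C)(C)C
F7 | step 8 | benzyl (2Z)-3-chloro-5-[(tert-butyldimethylsilyl)oxy]pent-2-enoate | O=C(OCc1ccccc1)/C=C(\Cl)CCO[Si](C)(C)C(C)(C)C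
F8 | step 12 | S-(pyridin-2-yl) thioester of seco acid 19 | COc1cc(C)c(C(=O)Sc2ccccn2)c(Oc2c(O)c(C)c(O)c(C(=O)OC)c2C2OCC(C)(C)CO2)c1CO[Si](C)(C)C(C)(C)C
F9 | step 13 | depsidone methyl ester aldehyde (a6 CH2OH, b4 OH, b5 CO2Me, b6 CHO) | COc1cc(C)c2c(c1CO)Oc1c(c(C)c(O)c(C(=O)OC)c1C=O)OC2=O
F10 | step 14 | (R)-diacetate (lactol O-acetate and a6 CH2OAc, b4 OH free) | COc1cc(C)c2c(c1COC(C)=O)Oc1c(c(C)c(O)c3c1[C@H](OC(C)=O)OC3=O)OC2=O
F11 | step 15 | (S)-lactol, enantiomer of 23 | COc1cc(C)c2c(c1CO)Oc1c(c(C)c(O)c3c1[C@@H](O)OC3=O)OC2=O
A1 | alternative 1 | depsidone with a6 aldehyde, b4 benzyl ether and phthalide CH2 | COc1cc(C)c2c(c1C=O)Oc1c(c(C)c(OCc4ccccc4)c3c1COC3=O)OC2=O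
A2 | alternative 1 | 7-(benzyloxy)-4,5-dihydroxy-6-methyl-2-benzofuran-1(3H)-one | Oc1c(O)c(C)c(OCc2ccccc2)c2c1COC2=O
A3 | alternative 1 | 2-fluoro-3-iodo-6-methoxy-4-methylbenzaldehyde | COc1cc(C)c(I)c(F)c1C=O
A4 | alternative 2 | depsidone with a2 and the a6 CH2O group joined through a diisopropylsilyl bridge | COc1c2c(C)c3c(c1CO[Si]2(C(C)C)C(C)C)Oc1c(c(C)c(OCOC)c(C(=O)OC)c1C(OC)OC)OC3=O
A5 | alternative 2 | tethered triyne: ring B with b1 O–C≡C–CH2–O–Si(i-Pr)2–C≡C–OMe and b2 but-2-ynoate | COC#C[Si](C(C)C)(C(C)C)OCC#COc1c(OC(=O)C#CC)c(C)c(OCOC)c(C(=O)OC)c1C(OC)OC
A6 | alternative 3 | protected target with the lactol as its (R)-O-benzyl acetal | COc1cc(C)c2c(c1CO[Si](C)(C)C(C)(C)C)Oc1c(c(C)c(OCc4ccccc4)c3c1[C@H](OCc5ccccc5)OC3=O)OC2=O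
A7 | alternative 3 | depsidone ortho-bromo aldehyde (b5 Br, b6 CHO, b4 OBn, a6 CH2OSi(t-Bu)Me2) | COc1cc(C)c2c(c1CO[Si](C)(C)C(C)(C)C)Oc1c(c(C)c(OCc4ccccc4)c(Br)c1C=O)OC2=O
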